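Late in Wednesday's run, at 10.0 h, you read 55.9 % of product, yet the bench habit of so many percent an hour, taken from its first reading of 8.1 % at 1.00 h, promised 81.0 %. Carried on to the 15 h of eta, that same pace gives 122 %, which is more than the charge holds, so the straight line has a border.

in all of them: substrate 10 mM; gas 1.3 mM (held)

| charge | initiator | remark | time |
|---|---|---|---|
| Sunday's | 0.52 mol% | run made earlier |  |
| Thursday's | 0.82 mol% | run made earlier |  |
| Wednesday's | 1.3 mol% | run made earlier |  |
| delta | 0.6 mol% |  | 5.0 h |
| eta | 1.2 mol% |  | 15 h |

| run | time / h | product / % | substrate / % |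
|---|---|---|---|
| Sunday's | 0.833 | 5.8 | 96.0 |
| Sunday's | 1.50 | 7.5 | 91.6 |
| Sunday's | 3.00 | 14.3 | 87.4 |
| Sunday's | 6.00 | 24.9 | 73.7 |
| Sunday's | 10.0 | 40.1 | 60.4 |
| Thursday's | 0.833 | 5.0 | 95.6 |
| Thursday's | 1.50 | 10.0 | 90.8 |
| Thursday's | 3.00 | 15.7 | 83.3 |
| Thursday's | 6.00 | 33.4 | 67.6 |
| Thursday's | 10.0 | 46.5 | 51.5 |
| Wednesday's | 1.00 | 8.1 | 92.3 |
| Wednesday's | 2.50 | 17.0 | 81.8 |
| Wednesday's | 5.00 | 33.2 | 65.7 |
| Wednesday's | 8.00 | 49.1 | 52.1 |
| Wednesday's | 10.0 | 55.9 | 44.9 |

(each reading ± 1 percentage point)

- the flask that ends with the higher amount of product, in percent of the substrate charged, or "neither" when 2 percentage points or less lies between them (delta / eta / neither)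
- final product, as a percentage of the substrate charged, in delta
- final product, as a percentage of the substrate charged, in eta

- at the start none of reagent is dissolved
- the analysis behind the earlier runs scatters by 1 percentage point, standard deviation
- reactions considered so far: 2 second chain carrier -> ended chains; substrate + initiating radical -> capped initiator + first chain carrier; substrate + second chain carrier -> by-product + first chain carrier; reagent + first chain carrier -> product + second chain carrier; initiator -> 2 initiating radical; gas <-> reagent

The concentration to watch is that of the second chain carrier: the initiator feeds it and pairs of it end, so its steady level should go with the square root of the initiator concentration, and the substrate should then fall pseudo-first-order, losing a fixed share of what is left each hour. Wednesday's last substrate reading, 44.9 %, gives the logarithm of charge over remainder per hour, the Wednesday constant 0.0801 h⁻¹. As a check, the constants read from Wednesday's and Sunday's runs at that same time stand in the ratio 1.59, for loadings in the ratio 2.50, whose square root is 1.58.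

Scaled by that root, I reckon 0.0544 h⁻¹ for delta and 0.0769 h⁻¹ for eta. The asked time divided by the substrate's lifetime, one over the constant, is the ratio that marks the border: it is 0.272 in delta, still near the straight line, but 1.15 in eta, well past it. So I expect 23.8 % of product in delta and 68.5 % in eta, more in eta. The forecast, using constants from all three runs where I scaled from one reading, holds that “These constants scale with the square root of initiator” and says 24 % for delta, 68 % for eta, and eta ahead.

The flask gives 24.1 % in delta and 68.9 % in eta, so eta ends higher.

    2 second chain carrier → ended chains (k = 5.00 × 10⁷ M⁻¹ s⁻¹)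
    substrate + initiating radical → capped initiator + first chain carrier (k = 2.10 × 10⁵ M⁻¹ s⁻¹)
    substrate + second chain carrier → by-product + first chain carrier (k = 18000 M⁻¹ s⁻¹)
    reagent + first chain carrier → product + second chain carrier (k = 65000 M⁻¹ s⁻¹)
    initiator → 2 initiating radical (k = 0.00220 h⁻¹)
    gas ⇌ reagent, rate k6*(csat - [reagent]) (kL = 1.20 h⁻¹)

Take eta again with 2.5 mM of substrate, loading and time held: the initiator concentration is a quarter of eta's, so the Wednesday constant, scaled, becomes 0.0385 h⁻¹, half of eta's, and predicts 43.9 % of product. That flask holds 44.2 % of product and 55.8 % of substrate at 15.0 h.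

(The numbers in the tables come from a simulation for an exercise.)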